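| flask | Yx | Kj | Ju | remark | time |
|---|---|---|---|---|---|
| Sunday's | 1.4 mM | 1 mM | 2 mM (fed, over 1.5 s) | run made earlier |  |
| Wednesday's | 2.2 mM | 1 mM | 2 mM (fed, over 1.5 s) | run made earlier |  |
| Saturday's | 1 mM | 1 mM | 3 mM (fed, over 1.5 s) | run made earlier |  |
| flask | 1.0 mM | 1.00 mM | 2.00 mM (fed, over 1.5 s) |  | 20 min |

| run | time / min | Qo / % | Ky / % |
|---|---|---|---|
| Sunday's | 1.50 | 7.7 | 8.3 |
| Sunday's | 4.00 | 7.1 | 8.6 |
| Sunday's | 8.00 | 6.3 | 8.1 |
| Sunday's | 12.0 | 5.6 | 7.3 |
| Wednesday's | 1.00 | 4.1 | 3.8 |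
| Wednesday's | 2.00 | 5.2 | 4.4 |
| Wednesday's | 5.00 | 6.2 | 4.7 |
| Wednesday's | 12.0 | 5.0 | 4.0 |
| Saturday's | 3.00 | 8.8 | 11.9 |
| Saturday's | 6.00 | 8.6 | 11.4 |
| Saturday's | 10.0 | 8.8 | 11.4 |
| Saturday's | 12.0 | 8.8 | 11.7 |

(standard deviation of a reading: 0.5 percentage points)

- which holds at 20 min: what has brought the reaction to rest, or that it has not come to rest (all of Yx has reacted / Kj has run out first / it is still moving / forward and back rates have come level)
- Qo at 20 min, in percent of the Yx charged
- Ky at 20 min, in percent of the Yx charged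
- amount of Qo if the flask were left three thousand times as long, in percent of the Yx charged

- the reaction counts as stopped when no species that holds the Yx changes by six tenths of a point or more over the second half of the time

- The ratio cKy/cQo says more than either reading. On Sunday's run it stands at 1.29 at 8.00 min and 1.30 at 12.0 min; on Wednesday's run it reads 0.758 at 5.00 min and 0.800 at 12.0 min. Each ratio carries the scatter of 0.5 percentage points in its two readings.
- First instants: the feed of 1.5 s is far shorter than the earliest reading, 1.00 min, so we treat Ju as dosed at once. Wednesday's run already shows Qo 4.1% at that reading, against its highest reading of 6.2%.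
- Middle: Sunday's and Wednesday's runs share their Kj and Ju and differ in Yx, so we read the fall of the late ratio per mM of Yx charged, the ratio slope: 0.629 mM⁻¹. Our flask has the same Kj and Ju, so the line gives it a ratio of 1.56.
- End: Saturday's run is flat from 3.00 min on, with Qo and Ky together at 20.5% of the Yx charged. We therefore bet that our flask comes to rest with forward and back rates level and Yx still present. Taking Saturday's Qo of 8.8% for it, our own reckoning gives Ky 13.7%, and Qo should stay there on long standing.
- The forecast says all of Yx has reacted, with Qo 9.3%, Ky 11.2% and Qo 9.3% on long standing: “Yx is gone quickly and the levels freeze”. Its ending and its lower Ky differ from ours.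
- The simulated flask gives forward and back rates have come level, with Qo 8.84%, Ky 12.6% and Qo 8.84% on long standing. Yx stands at 57%.

    Yx + Kj ⇌ Ju + Qe (K = 4.00, k = 100 M⁻¹ s⁻¹)
    Qo ⇌ Ek (K = 1.30, k = 0.130 s⁻¹)
    Qo + Kj ⇌ Ju + Ky (K = 34.0, k = 430 M⁻¹ s⁻¹)
    Qe + Kj ⇌ Ju + Qo (K = 22.0, k = 260 M⁻¹ s⁻¹)

- The flask's ratio is 1.43, against 1.56 from the slope. One part of the reason for Ky's level is the back step Ju + Ky to Qo + Kj: a run without it ends differently, with Ky 32.3% instead of 12.6%.
- In the neighbour flask with 0.40 mM of Yx, the slope 0.629 mM⁻¹ gives a ratio of 1.93. The computed flask has Qo 13.7% and Ky 40.1%, a ratio of 2.93, higher than the line gives.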